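(The earlier runs and the new flask are simulated for substances that don't exist, and the scatter is random.)

| flask | substrate | partner | free catalyst | temperature | remark | time |
|---|---|---|---|---|---|---|
| amber | 1 M | 0.70 M (fed, over 80 s) | 5.6 mM | 18 °C | run made earlier; the fed solution adds 0.10 times the starting volume |  |
| green | 1 M | 0.70 M (fed, over 80 s) | 10 mM | 34 °C | run made earlier; the fed solution adds 0.10 times the starting volume |  |
| violet | 1 M | 0.70 M (fed, over 80 s) | 16 mM | 18 °C | run made earlier; the fed solution adds 0.10 times the starting volume |  |
| Friday's | 1.0 M | 0.700 M (fed, over 150 s) | 20 mM |  | at 10 °C throughout; the fed solution adds 0.10 times the starting volume | 2.5 min |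
| Sunday's | 1.0 M | 0.700 M (fed, over 80 s) | 5.0 mM |  | at 10 °C until 80 s, from then on at 40 °C; the fed solution adds 0.10 times the starting volume | 2.5 min |

- amber (time / s: target / %, substrate / %): 10.0: 10, 90; 20.0: 18, 84; 50.0: 46, 60; 120: 69, 33
- green (time / s: target / %, substrate / %): 10.0: 9, 94; 15.0: 10, 82; 25.0: 18, 78; 40.0: 33, 64
- violet (time / s: target / %, substrate / %): 12.0: 12, 92; 40.0: 33, 66; 60.0: 55, 48; 120: 73, 32

(scatter of a reading: 2 percentage points)

- the flask that ends with the higher amount of target, in percent of the substrate charged, or "neither" when 2 percentage points or less lies between them (Friday's / Sunday's / neither)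
- final target, as a percentage of the substrate charged, in Friday's
- final target, as a percentage of the substrate charged, in Sunday's

- charges are per starting volume, the dose included; the dosed solution carries all of it
- the numbers in the tables scatter with a standard deviation of 2 percentage points

At early times, target in the amber, green and violet runs climbs along the dose of partner. At 50.0 s amber reads 46% against 43.8% for the partner fed so far, and at 40.0 s green reads 33% against 35.0%. Amber's gap of 2.3 points and green's of 2 points are about the size of the scatter of 2 points. Substrate falls as target rises, so we read one partner per target.

We therefore draw each flask as a straight line with a knee at the end of the dose. Above the knee stands a level, the ceiling: 70.0%, the charge of partner over the charge of substrate. Partner is the limiting reagent, and 30.0% of the substrate stays over. At 120 s, amber reads 69%, 1 point under that level, and violet 73%, 3 points over it, against a scatter of 2 points.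

Sunday's flask reaches its knee at 80 s and then has 70.0 s, longer than the 40.0 s after which amber stood at the level, so we put it on the ceiling. Friday's line climbs at about half that slope and meets its knee at the moment of sampling, so any lag stays in the flask.

Going round once more, we take green's gap as a lag and scale it by feed per catalyst. Friday's feed per catalyst is a quarter of green's, which gives 0.53 points. Friday's flask is colder, though, and these readings give no temperature dependence, so we expect it slightly under the ceiling, within the margin of 2 points.

The forecast gives 69% for Friday's and 69.5% for Sunday's, and its choice is neither: “so I expect no real difference”.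

Friday's flask ends at 69.3% and Sunday's at 70.0%, so the answer is neither.

    partner + free catalyst ⇌ catalyst intermediate A (K = 2.40 L mol⁻¹, k = 1100 L mol⁻¹ s⁻¹, Ea = 37.0 kJ mol⁻¹, ΔH = −12.0 kJ mol⁻¹)
    substrate + catalyst intermediate A → catalyst intermediate B (k = 60.0 L mol⁻¹ s⁻¹, Ea = 39.0 kJ mol⁻¹)
    catalyst intermediate B → free catalyst + target (k = 39.0 s⁻¹, Ea = 60.0 kJ mol⁻¹)
    (constants at 10 °C)

The end value hides what to watch at Sunday's knee: at 1.33 min Sunday's flask held 65.4% target, under the ceiling of 70.0%, with 6.42% of the partner's own charge still unreacted. A neighbour of Sunday's flask with 1.7 M of substrate has a ceiling of 41.2%, and it ended at 41.2%.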